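**Plan**
- Retrosynthesis: the ring B–CH2 bond to ring C is cut first (Mannich-base alkylation). The two butyryl C–C bonds (on a1 of ring A and on ring B) go next. Ring A is then opened across a4–a5 and a1–a6, the a3–a4 bond being the one that closes the ring, which leads back to a cyclobutenone and a siloxyalkyne.
- Enabling feature: in ring A (a1 butyryl carbon, a2 C–O, a3 CMe2, a4 C–O, a5 carbon bearing the CH2 link to ring B, a6 C=O) the quaternary a3 sits between two oxygenated carbons. A vinylketene–alkyne annulation that ends by 6π closure onto a3 therefore gives a dienone that cannot aromatise and already has the trione oxidation level.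
- Forward: ring B (phloroglucinol as its tribenzyl ether) is extended to a propargylic siloxyalkyne, and ring A is annulated onto it. The enol ethers and benzyl ethers are then removed and both butyryl groups are introduced. Ring C (from 2,4,6-trihydroxyacetophenone) is attached last through its Mannich base.
- Stereochemistry: the target has no stereocentre and no configurationally fixed double bond, so nothing has to be set.

Key step: step 7

Remark: the enolised triones are written as single tautomers (those of the target SMILES); partially reacted stages of one repeated operation within a step (partial benzylation or debenzylation, monomethylation, monoacylation) are not numbered separately.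

**Step 1**
Reactants: 1 isobutyryl chloride; 2 ethoxyethyne
Product: 4 3-ethoxy-4,4-dimethylcyclobut-2-en-1-one, via dimethylketene 3 (not isolated)
Conditions: Et3N, Et2O, 0 → 35 °C
Reagents that add atoms: none
Why: Triethylamine dehydrochlorinates 1 to dimethylketene, which undergoes the known regioselective [2+2] cycloaddition with the electron-rich ynol ether (its CH terminus bonding to the ketene carbonyl carbon) to give the 3-ethoxycyclobutenone.

**Step 2**
Reactants: 5 phloroglucinol; 6 benzyl bromide
Product: 7 1,3,5-tris(benzyloxy)benzene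
Conditions: BnBr, K2CO3, DMF, 25 → 60 °C
Reagents that add atoms: benzyl bromide (6), BrCc1ccccc1
Why: Williamson O-alkylation of the phenoxide in a polar aprotic solvent, the C-benzylated by-products typical of phloroglucinol being removed by crystallisation.

**Step 3**
Reactants: 7 1,3,5-tris(benzyloxy)benzene
Product: 8 2-bromo-1,3,5-tris(benzyloxy)benzene
Conditions: NBS, CH2Cl2, −78 → 0 °C
Reagents that add atoms: N-bromosuccinimide, O=C1CCC(=O)N1Br
Why: Electrophilic aromatic bromination of the strongly activated ring, held at the monobromide by one equivalent of reagent at low temperature (the three free positions are equivalent).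

**Step 4**
Reactants: 8 2-bromo-1,3,5-tris(benzyloxy)benzene; 9 3-bromo-1-(trimethylsilyl)prop-1-yne
Product: 11 trimethyl{3-[2,4,6-tris(benzyloxy)phenyl]prop-1-yn-1-yl}silane, via arylmagnesium bromide 10 (not isolated)
Conditions: Mg, THF, 50 °C; then CuBr·SMe2 (5 mol %), 9, THF, 0 → 25 °C
Reagents that add atoms: 3-bromo-1-(trimethylsilyl)prop-1-yne (9), C[Si](C)(C)C#CCBr
Why: Grignard formation followed by copper-catalysed SN2 alkylation with a propargylic bromide, in which the trimethylsilyl cap blocks SN2′ attack (allene formation) and masks the acidic alkyne C–H.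

**Step 5**
Reactants: 11 trimethyl{3-[2,4,6-tris(benzyloxy)phenyl]prop-1-yn-1-yl}silane
Product: 12 1,3,5-tris(benzyloxy)-2-(prop-2-yn-1-yl)benzene
Conditions: K2CO3 (0.2 equiv), MeOH/THF, 0 °C
Reagents that add atoms: none
Why: Carbonate-catalysed methanolysis of the alkynyl C–Si bond (protodesilylation), run cold and briefly so that the benzylic propargylic CH2 is not isomerised to the allene.

**Step 6**
Reactants: 12 1,3,5-tris(benzyloxy)-2-(prop-2-yn-1-yl)benzene
Product: 15 triisopropyl({3-[2,4,6-tris(benzyloxy)phenyl]prop-1-yn-1-yl}oxy)silane, via lithium acetylide 13 (not isolated), via lithium ynolate 14 (not isolated)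
Conditions: LiN(SiMe3)2 (2.1 equiv), t-BuOOH, THF, −78 → 0 °C; then i-Pr3SiOTf, −78 °C
Reagents that add atoms: tert-butyl hydroperoxide, CC(C)(C)OO; triisopropylsilyl trifluoromethanesulfonate, CC(C)[Si](OS(=O)(=O)C(F)(F)F)(C(C)C)C(C)C
Why: The lithium acetylide attacks the electrophilic oxygen of lithium tert-butyl peroxide to give the lithium ynolate, which the bulky silyl triflate traps on oxygen, the known acetylide-oxidation route to triisopropylsiloxyalkynes.

**Step 7**
Reactants: 4 3-ethoxy-4,4-dimethylcyclobut-2-en-1-one; 15 triisopropyl({3-[2,4,6-tris(benzyloxy)phenyl]prop-1-yn-1-yl}oxy)silane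
Product: 19 5-ethoxy-6,6-dimethyl-3-[(triisopropylsilyl)oxy]-2-[2,4,6-tris(benzyloxy)benzyl]cyclohexa-2,4-dien-1-one, via vinylketene 16 (not isolated), via 4-vinylcyclobutenone 17 (not isolated), via dienylketene 18 (not isolated)
Conditions: 4 (2 equiv), PhMe, 110 °C, sealed tube, argon
Reagents that add atoms: none
Why: Heating opens 4 by 4π electrocyclic ring opening to vinylketene 16, whose ketene C=C adds to the electron-rich triple bond of 15 in a [2+2] cycloaddition to give 4-vinylcyclobutenone 17, and a second 4π opening delivers dienylketene 18. Ring A then closes by thermal 6π electrocyclisation of 18, the ketene carbon bonding to the CMe2 terminus (a4–a3), and because that carbon is quaternary the product cannot tautomerise to a phenol and stays as cyclohexa-2,4-dienone 19 with a2 and a6 as enol ethers. The closest known reaction type is the Danheiser annulation of cyclobutenones with alkoxy- and siloxyalkynes, in the variant where a 4,4-disubstituted cyclobutenone gives a cyclohexadienone. The selectivity needed is the orientation of the ketene–alkyne [2+2] step: the siloxy group makes the alkyne carbon carrying the arylmethyl group the nucleophilic terminus, so it bonds to the ketene carbonyl carbon (a4–a5) while the oxygen-bearing alkyne carbon bonds to the ketene CH (a1–a6), which places the CH2 link next to the carbonyl that flanks CMe2. No stereocentre remains in 19 (the sp3 CH of 17 is transient and racemic), and a silyl rather than an ethyl ynol ether is used because it cannot fragment by retro-ene loss of ethylene at the reaction temperature.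

**Step 8**
Reactants: 19 5-ethoxy-6,6-dimethyl-3-[(triisopropylsilyl)oxy]-2-[2,4,6-tris(benzyloxy)benzyl]cyclohexa-2,4-dien-1-one
Product: 20 3,5-dihydroxy-4,4-dimethyl-2-[2,4,6-tris(benzyloxy)benzyl]cyclohexa-2,5-dien-1-one
Conditions: 1 M aq. HCl, THF, 40 °C
Reagents that add atoms: water, O
Why: Acid hydrolysis of a silyl enol ether and of a vinylogous-ester enol ether to the enolised β-triketone, under which benzyl aryl ethers are stable.

**Step 9**
Reactants: 20 3,5-dihydroxy-4,4-dimethyl-2-[2,4,6-tris(benzyloxy)benzyl]cyclohexa-2,5-dien-1-one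
Product: 21 3,5-dihydroxy-4,4-dimethyl-2-(2,4,6-trihydroxybenzyl)cyclohexa-2,5-dien-1-one
Conditions: H2 (1 atm), 10% Pd/C, EtOAc/MeOH, 25 °C
Reagents that add atoms: none
Why: Catalytic hydrogenolysis of the three benzyl aryl ethers under neutral conditions, which leaves the enolised trione and the CH2 link between the rings untouched.

**Step 10**
Reactants: 21 3,5-dihydroxy-4,4-dimethyl-2-(2,4,6-trihydroxybenzyl)cyclohexa-2,5-dien-1-one; 22 butanoyl chloride
Product: 23 2-butanoyl-6-(3-butanoyl-2,4,6-trihydroxybenzyl)-3,5-dihydroxy-4,4-dimethylcyclohexa-2,5-dien-1-one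
Conditions: n-PrCOCl (2.2 equiv), AlCl3, PhNO2, 25 → 45 °C; then ice/aq. HCl
Reagents that add atoms: butanoyl chloride (22), CCCC(Cl)=O
Why: Lewis-acid C-acylation, namely Friedel–Crafts acylation at one of the two equivalent free carbons of ring B and C-acylation of the enol carbon a1 of ring A (directly or by O-acylation and Fries-type shift), as known for phloroglucinol and for filicinic acid, the first acyl group deactivating ring B against a second one.

**Step 11**
Reactants: 24 2,4,6-trihydroxyacetophenone; 25 iodomethane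
Product: 26 2-acetyl-3,5-dihydroxy-4,4-dimethylcyclohexa-2,5-dien-1-one (acetylfilicinic acid)
Conditions: MeI, NaOMe, MeOH, 0 → 25 °C; then aq. HCl
Reagents that add atoms: iodomethane (25), CI
Why: Double C-methylation of the phloroacetophenone polyanion at one ring carbon, the second methylation dearomatising the ring to the gem-dimethyl trione, which is the standard preparation of acylfilicinic acids.

**Step 12**
Reactants: 26 acetylfilicinic acid; 27 N,N-dimethylmethyleneiminium iodide (Eschenmoser's salt)
Product: 28 2-acetyl-6-[(dimethylamino)methyl]-3,5-dihydroxy-4,4-dimethylcyclohexa-2,5-dien-1-one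
Conditions: Me2N=CH2 I, i-Pr2NEt, CH2Cl2, 0 → 25 °C
Reagents that add atoms: N,N-dimethylmethyleneiminium iodide (27), C=[N+](C)C.[I-]
Why: Mannich reaction of the only C–H enol carbon of the trione with a preformed iminium salt, which avoids free formaldehyde and therefore the symmetric methylene-bis dimer.

**Step 13**
Reactants: 23 2-butanoyl-6-(3-butanoyl-2,4,6-trihydroxybenzyl)-3,5-dihydroxy-4,4-dimethylcyclohexa-2,5-dien-1-one; 28 2-acetyl-6-[(dimethylamino)methyl]-3,5-dihydroxy-4,4-dimethylcyclohexa-2,5-dien-1-one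
Product: 30 2-acetyl-6-{3-butanoyl-5-[(5-butanoyl-2,4-dihydroxy-3,3-dimethyl-6-oxocyclohexa-1,4-dien-1-yl)methyl]-2,4,6-trihydroxybenzyl}-3,5-dihydroxy-4,4-dimethylcyclohexa-2,5-dien-1-one (target), via methylene trione 29 (not isolated)
Conditions: 28 (1.5 equiv), 1,4-dioxane, 80 °C, argon
Reagents that add atoms: none
Why: Thermal elimination of dimethylamine from the Mannich base gives the 6-methylene trione 29, a reactive Michael acceptor that is captured by the single free carbon of ring B (Michael/Friedel–Crafts alkylation), the known way to unsymmetrical methylene-bridged acylphloroglucinols.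

**Compound list**
1 | isobutyryl chloride | CC(C)C(Cl)=O | starting material
2 | ethoxyethyne | CCOC#C | starting material
3 | dimethylketene (not isolated) | CC(C)=C=O | intermediate
4 | 3-ethoxy-4,4-dimethylcyclobut-2-en-1-one | CCOC1=CC(=O)C1(C)C | intermediate
5 | phloroglucinol | Oc1cc(O)cc(O)c1 | starting material
6 | benzyl bromide | BrCc1ccccc1 | starting material
7 | 1,3,5-tris(benzyloxy)benzene | c1ccc(COc2cc(OCc3ccccc3)cc(OCc3ccccc3)c2)cc1 | intermediate
8 | 2-bromo-1,3,5-tris(benzyloxy)benzene | Brc1c(OCc2ccccc2)cc(OCc2ccccc2)cc1OCc1ccccc1 | intermediate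
9 | 3-bromo-1-(trimethylsilyl)prop-1-yne | C[Si](C)(C)C#CCBr | starting material
10 | [2,4,6-tris(benzyloxy)phenyl]magnesium bromide (not isolated) | Br[Mg]c1c(OCc2ccccc2)cc(OCc2ccccc2)cc1OCc1ccccc1 | intermediate
11 | trimethyl{3-[2,4,6-tris(benzyloxy)phenyl]prop-1-yn-1-yl}silane | C[Si](C)(C)C#CCc1c(OCc2ccccc2)cc(OCc2ccccc2)cc1OCc1ccccc1 | intermediate
12 | 1,3,5-tris(benzyloxy)-2-(prop-2-yn-1-yl)benzene | C#CCc1c(OCc2ccccc2)cc(OCc2ccccc2)cc1OCc1ccccc1 | intermediate
13 | lithium 3-[2,4,6-tris(benzyloxy)phenyl]prop-1-yn-1-ide (not isolated) | [Li]C#CCc1c(OCc2ccccc2)cc(OCc2ccccc2)cc1OCc1ccccc1 | intermediate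
14 | lithium 3-[2,4,6-tris(benzyloxy)phenyl]prop-1-yn-1-olate (not isolated) | [Li]OC#CCc1c(OCc2ccccc2)cc(OCc2ccccc2)cc1OCc1ccccc1 | intermediate
15 | triisopropyl({3-[2,4,6-tris(benzyloxy)phenyl]prop-1-yn-1-yl}oxy)silane | CC(C)[Si](OC#CCc1c(OCc2ccccc2)cc(OCc2ccccc2)cc1OCc1ccccc1)(C(C)C)C(C)C | intermediate
16 | 3-ethoxy-4-methylpenta-1,3-dien-1-one (vinylketene, not isolated) | CCOC(C=C=O)=C(C)C | intermediate
17 | 4-(1-ethoxy-2-methylprop-1-en-1-yl)-3-[(triisopropylsilyl)oxy]-2-[2,4,6-tris(benzyloxy)benzyl]cyclobut-2-en-1-one (racemic, not isolated) | CCOC(=C(C)C)C1C(=O)C(Cc2c(OCc3ccccc3)cc(OCc3ccccc3)cc2OCc2ccccc2)=C1O[Si](C(C)C)(C(C)C)C(C)C | intermediate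
18 | (3E)-5-ethoxy-6-methyl-3-[(triisopropylsilyl)oxy]-2-[2,4,6-tris(benzyloxy)benzyl]hepta-1,3,5-trien-1-one (dienylketene, not isolated) | O=C=C(Cc1c(OCc2ccccc2)cc(OCc2ccccc2)cc1OCc1ccccc1)/C(O[Si](C(C)C)(C(C)C)C(C)C)=C\C(OCC)=C(C)C | intermediate
19 | 5-ethoxy-6,6-dimethyl-3-[(triisopropylsilyl)oxy]-2-[2,4,6-tris(benzyloxy)benzyl]cyclohexa-2,4-dien-1-one | CCOC1=CC(O[Si](C(C)C)(C(C)C)C(C)C)=C(Cc2c(OCc3ccccc3)cc(OCc3ccccc3)cc2OCc2ccccc2)C(=O)C1(C)C | intermediate
20 | 3,5-dihydroxy-4,4-dimethyl-2-[2,4,6-tris(benzyloxy)benzyl]cyclohexa-2,5-dien-1-one | CC1(C)C(O)=CC(=O)C(Cc2c(OCc3ccccc3)cc(OCc3ccccc3)cc2OCc2ccccc2)=C1O | intermediate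
21 | 3,5-dihydroxy-4,4-dimethyl-2-(2,4,6-trihydroxybenzyl)cyclohexa-2,5-dien-1-one | CC1(C)C(O)=CC(=O)C(Cc2c(O)cc(O)cc2O)=C1O | intermediate
22 | butanoyl chloride | CCCC(Cl)=O | starting material
23 | 2-butanoyl-6-(3-butanoyl-2,4,6-trihydroxybenzyl)-3,5-dihydroxy-4,4-dimethylcyclohexa-2,5-dien-1-one | CCCC(=O)C1=C(O)C(C)(C)C(O)=C(Cc2c(O)cc(O)c(C(=O)CCC)c2O)C1=O | intermediate
24 | 2,4,6-trihydroxyacetophenone | CC(=O)c1c(O)cc(O)cc1O | starting material
25 | iodomethane | CI | starting material
26 | 2-acetyl-3,5-dihydroxy-4,4-dimethylcyclohexa-2,5-dien-1-one (acetylfilicinic acid) | CC(=O)C1=C(O)C(C)(C)C(O)=CC1=O | intermediate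
27 | N,N-dimethylmethyleneiminium iodide (Eschenmoser's salt) | C=[N+](C)C.[I-] | starting material
28 | 2-acetyl-6-[(dimethylamino)methyl]-3,5-dihydroxy-4,4-dimethylcyclohexa-2,5-dien-1-one | CC(=O)C1=C(O)C(C)(C)C(O)=C(CN(C)C)C1=O | intermediate
29 | 2-acetyl-3-hydroxy-4,4-dimethyl-6-methylidenecyclohex-2-ene-1,5-dione (not isolated) | C=C1C(=O)C(C(C)=O)=C(O)C(C)(C)C1=O | intermediate
30 | 2-acetyl-6-{3-butanoyl-5-[(5-butanoyl-2,4-dihydroxy-3,3-dimethyl-6-oxocyclohexa-1,4-dien-1-yl)methyl]-2,4,6-trihydroxybenzyl}-3,5-dihydroxy-4,4-dimethylcyclohexa-2,5-dien-1-one | CCCC(=O)C1=C(O)C(C)(C)C(O)=C(Cc2c(O)c(CC3=C(O)C(C)(C)C(O)=C(C(C)=O)C3=O)c(O)c(C(=O)CCC)c2O)C1=O | target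

**Count**
Total steps: 13. Longest linear sequence: 10 steps (steps 2–10 and 13, from phloroglucinol).

**Steps most likely to fail**

1. Step 7. The alkoxy-stabilised cyclobutenone may open too slowly, so that thermal decay of the siloxyalkyne (1,3-silyl shift) or ketene self-condensation outruns the annulation. The fallback makes the same vinylketene without heat; it sets out from 15 and comes back to the route at 19. Commercial ethyl 4-methyl-3-oxopentanoate F1 is converted with HC(OEt)3, EtOH and catalytic H2SO4 into ethyl (E)-3-ethoxy-4-methylpent-2-enoate F2. Saponification (LiOH, aq. THF) gives (E)-3-ethoxy-4-methylpent-2-enoic acid F3, and (COCl)2 with catalytic DMF gives (E)-3-ethoxy-4-methylpent-2-enoyl chloride F4. Slow addition of F4 to 15 and Et3N in CH2Cl2 at 25 °C generates 16 by 1,4-elimination of HCl, so that 17 forms without heating; brief warming in PhMe at 80 °C then takes 17 through 18 to 19.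

2. Step 10. Under AlCl3 and the HCl it releases, the ring A–CH2–ring B bond may ionise (retro-Friedel–Crafts loss of the trihydroxybenzyl unit), and acylation may stop short or run on to a second acyl group on ring B. The fallback acylates before the phenols are unmasked and without a metal Lewis acid; it sets out from 20 and comes back at 23. Butanoic acid, DCC and DMAP in CH2Cl2 O-acylate the ring A enol, and DMAP shifts the acyl group to a1, giving 2-butanoyl-3,5-dihydroxy-4,4-dimethyl-6-[2,4,6-tris(benzyloxy)benzyl]cyclohexa-2,5-dien-1-one F5. The benzyl-protected ring B is then acylated by the mixed anhydride of butanoic acid and (CF3CO)2O in CH2Cl2 at 25 °C, giving 2-butanoyl-6-[3-butanoyl-2,4,6-tris(benzyloxy)benzyl]-3,5-dihydroxy-4,4-dimethylcyclohexa-2,5-dien-1-one F6. Hydrogenolysis (H2, Pd/C, EtOAc/MeOH) gives 23.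

3. Step 13. The methylene bridges may scramble by reversible retro-Michael fragmentation in the amine-containing medium, and the ring C electrophile may be consumed by self-condensation. The fallback reverses the roles of the partners; it sets out from 23 and comes back at 30. Treatment of 23 with Eschenmoser's salt and i-Pr2NEt in CH2Cl2 aminomethylates the one free carbon of ring B, giving 2-butanoyl-6-{3-butanoyl-5-[(dimethylamino)methyl]-2,4,6-trihydroxybenzyl}-3,5-dihydroxy-4,4-dimethylcyclohexa-2,5-dien-1-one F7. F7 cannot dimerise, and heating it with an excess of 26 in 1,4-dioxane at 80 °C generates the ring B quinone methide, which is trapped by the enol carbon of 26 to give 30.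

**Further compounds**
F1 | step 7 | ethyl 4-methyl-3-oxopentanoate | CCOC(=O)CC(=O)C(C)C
F2 | step 7 | ethyl (E)-3-ethoxy-4-methylpent-2-enoate | CCOC(=O)/C=C(/OCC)C(C)C
F3 | step 7 | (E)-3-ethoxy-4-methylpent-2-enoic acid | OC(=O)/C=C(/OCC)C(C)C
F4 | step 7 | (E)-3-ethoxy-4-methylpent-2-enoyl chloride | ClC(=O)/C=C(/OCC)C(C)C
F5 | step 10 | 2-butanoyl-3,5-dihydroxy-4,4-dimethyl-6-[2,4,6-tris(benzyloxy)benzyl]cyclohexa-2,5-dien-1-one | CCCC(=O)C1=C(O)C(C)(C)C(O)=C(Cc2c(OCc3ccccc3)cc(OCc3ccccc3)cc2OCc2ccccc2)C1=O
F6 | step 10 | 2-butanoyl-6-[3-butanoyl-2,4,6-tris(benzyloxy)benzyl]-3,5-dihydroxy-4,4-dimethylcyclohexa-2,5-dien-1-one | CCCC(=O)C1=C(O)C(C)(C)C(O)=C(Cc2c(OCc3ccccc3)cc(OCc3ccccc3)c(C(=O)CCC)c2OCc2ccccc2)C1=O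
F7 | step 13 | 2-butanoyl-6-{3-butanoyl-5-[(dimethylamino)methyl]-2,4,6-trihydroxybenzyl}-3,5-dihydroxy-4,4-dimethylcyclohexa-2,5-dien-1-one | CCCC(=O)C1=C(O)C(C)(C)C(O)=C(Cc2c(O)c(CN(C)C)c(O)c(C(=O)CCC)c2O)C1=O
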